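**Plan**
Retrosynthesis: the four silyl groups and the two acetates come off last, and the CH2OAc arms on C3 and C4 go back to esters. The oxolane goes back to a 2,3-dihydrofuran (C4=C5), which is cut at O1–C2 and C2–C3.
Enabling feature: C2 with its aryl is a single carbon bonded in the ring only to O1 and C3. The O1–C5–C4–C3 chain with the exocyclic carbons on C3 and C4 maps onto a 2-aroylbutenedioate, so a benzyl sulfonium ylide can deliver C2 first as nucleophile, then as electrophile.
Forward: one silylated protocatechualdehyde feeds both halves (homologation and Knoevenagel condensation to the acceptor; reduction, bromination and sulfide alkylation to the salt). The only ring closes in the annulation; C4=C5 hydrogenation, C5 epimerisation, ester reduction, acetylation and desilylation follow.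
Stereochemistry: 2,3-trans from the annulation, 3,4-cis from syn-hydrogenation on the face opposite the C3 ester, 4,5-trans from acid equilibration of benzylic C5.

Key step: step 7

Remark: the descriptors of the target define a meso compound (2,3-trans, 3,4-cis, 4,5-trans; mirror plane through O1 and the C3–C4 midpoint), so only relative configuration is controlled and chiral intermediates are racemic. Ring atoms are numbered O1, C2 (aryl), C3, C4, C5 (aryl) throughout.

Step 1
Reactants: 1 3,4-dihydroxybenzaldehyde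
Product: 2 3,4-bis(tert-butyldimethylsilyloxy)benzaldehyde
Conditions: TBSCl (2.4 equiv), imidazole (5 equiv), DMF, 0 °C to rt
Reagents that add atoms: tert-butyldimethylsilyl chloride, CC(C)(C)[Si](C)(C)Cl
Why: Imidazole-promoted silylation of both phenols is routine for this aldehyde and masks the catechol against base, hydride and oxidation until the last step.

Step 2
Reactants: 2 3,4-bis(tert-butyldimethylsilyloxy)benzaldehyde; 3 ethyl diazoacetate
Product: 4 ethyl 3-[3,4-bis(tert-butyldimethylsilyloxy)phenyl]-3-oxopropanoate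
Conditions: N2CHCO2Et (1.3 equiv), SnCl2 (0.2 equiv), CH2Cl2, rt
Reagents that add atoms: ethyl diazoacetate (3), CCOC(=O)C=[N+]=[N-]
Why: Roskamp homologation, in which the Lewis acid activates the aldehyde, the diazo ester adds and a 1,2-hydride shift with loss of nitrogen should give the β-keto ester while the aryl silyl ethers are untouched.

Step 3
Reactants: 4 ethyl 3-[3,4-bis(tert-butyldimethylsilyloxy)phenyl]-3-oxopropanoate; 5 ethyl glyoxylate
Product: 6 diethyl 2-[3,4-bis(tert-butyldimethylsilyloxy)benzoyl]but-2-enedioate (E/Z mixture, either isomer serves)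
Conditions: ethyl glyoxylate (1.5 equiv, toluene solution), piperidine (0.1 equiv), AcOH (0.1 equiv), 4 Å molecular sieves, toluene, 60 °C
Reagents that add atoms: ethyl glyoxylate (5), CCOC(=O)C=O
Why: Knoevenagel condensation of the active methylene with the very electrophilic glyoxylate aldehyde under piperidinium acetate catalysis, driven by removal of water; the alkene geometry is irrelevant because this carbon becomes sp3 in step 7.

Step 4
Reactants: 2 3,4-bis(tert-butyldimethylsilyloxy)benzaldehyde
Product: 7 [3,4-bis(tert-butyldimethylsilyloxy)phenyl]methanol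
Conditions: NaBH4, MeOH/THF, 0 °C
Reagents that add atoms: none
Why: Borohydride reduction of an aryl aldehyde, under which aryl silyl ethers are stable at 0 °C.

Step 5
Reactants: 7 [3,4-bis(tert-butyldimethylsilyloxy)phenyl]methanol
Product: 8 4-(bromomethyl)-1,2-bis(tert-butyldimethylsilyloxy)benzene
Conditions: CBr4, PPh3, CH2Cl2, 0 °C; used without storage
Reagents that add atoms: carbon tetrabromide, BrC(Br)(Br)Br
Why: Appel bromination converts the benzylic alcohol into the bromide under neutral conditions that spare the silyl ethers.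

Step 6
Reactants: 8 4-(bromomethyl)-1,2-bis(tert-butyldimethylsilyloxy)benzene; 9 dimethyl sulfide
Product: 10 [3,4-bis(tert-butyldimethylsilyloxy)benzyl]dimethylsulfonium bromide
Conditions: Me2S (5 equiv), acetone, rt, dark
Reagents that add atoms: dimethyl sulfide (9), CSC
Why: SN2 S-alkylation of the sulfide by an activated benzylic bromide; precipitation of the salt from acetone should pull the equilibrium to the product.

Step 7
Reactants: 6 diethyl 2-[3,4-bis(tert-butyldimethylsilyloxy)benzoyl]but-2-enedioate; 10 [3,4-bis(tert-butyldimethylsilyloxy)benzyl]dimethylsulfonium bromide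
Product: 13 diethyl trans-2,5-bis[3,4-bis(tert-butyldimethylsilyloxy)phenyl]-2,3-dihydrofuran-3,4-dicarboxylate (racemic), via benzylic sulfonium ylide 11 (not isolated), via sulfonium enolate betaine 12 (not isolated)
Conditions: Cs2CO3 (1.5 equiv, added last), dry MeCN, 0 °C to rt, Ar
Reagents that add atoms: none
Why: Carbonate deprotonates the salt to the semi-stabilised ylide 11, which adds to the CH carbon of the alkene in 6 because only this regiochemistry gives the doubly stabilised aroyl ester enolate 12 (C2–C3 bond). The aroyl enolate oxygen then displaces dimethyl sulfide from the former ylide carbon in a 5-exo-tet SN2 closure (O1–C2 bond), which forms the dihydrofuran ring. The closest known reaction type is the formal [4+1] annulation (Michael addition, then intramolecular O-alkylation) of sulfonium and pyridinium ylides with alkylidene 1,3-dicarbonyl compounds to trans-2,3-dihydrofurans. C2 and C3 are the new stereocentres; their trans relationship is substrate-controlled, since betaine formation is reversible, closure goes through the rotamer with the C2 aryl and the C3 ester apart, and any cis product can equilibrate through the acidic C3–H. The step needs O- over C-alkylation and ketone over ester oxygen; the cation-stabilising benzylic electrophile and the higher charge density on the aroyl oxygen favour both, and a cyclopropane from 3-exo-tet closure would be a donor–acceptor cyclopropane that should ring-expand (Cloke–Wilson rearrangement) to the same product.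

Step 8
Reactants: 13 diethyl trans-2,5-bis[3,4-bis(tert-butyldimethylsilyloxy)phenyl]-2,3-dihydrofuran-3,4-dicarboxylate
Product: 14 diethyl (2,3-trans-3,4-cis-4,5-cis)-2,5-bis[3,4-bis(tert-butyldimethylsilyloxy)phenyl]oxolane-3,4-dicarboxylate (racemic)
Conditions: H2 (20 bar), Rh/Al2O3 (5 wt% Rh), EtOAc, rt
Reagents that add atoms: none
Why: Heterogeneous syn-hydrogenation of a 2-aryl-4,5-dihydrofuran-3-carboxylate, in which both hydrogens should arrive at C4 and C5 from the face opposite the allylic C3 ester and so set 3,4-cis and 4,5-cis; rhodium on alumina is chosen over palladium to hold back hydrogenolysis of the benzylic C–O bonds.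

Step 9
Reactants: 14 diethyl (2,3-trans-3,4-cis-4,5-cis)-2,5-bis[3,4-bis(tert-butyldimethylsilyloxy)phenyl]oxolane-3,4-dicarboxylate
Product: 15 diethyl (2,3-trans-3,4-cis-4,5-trans)-2,5-bis[3,4-bis(tert-butyldimethylsilyloxy)phenyl]oxolane-3,4-dicarboxylate (meso)
Conditions: BF3·OEt2 (0.3 equiv), CH2Cl2, −20 to 0 °C
Reagents that add atoms: none
Why: Lewis-acid epimerisation of a 2-aryltetrahydrofuran under thermodynamic control, in which reversible ionisation of the benzylic C5–O1 bond to a para-oxygen-stabilised cation and reclosure should place the C5 aryl trans to the C4 ester; C3 and C4 are not touched and C2 is already trans, so the mixture should funnel to the meso isomer.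

Step 10
Reactants: 15 diethyl (2,3-trans-3,4-cis-4,5-trans)-2,5-bis[3,4-bis(tert-butyldimethylsilyloxy)phenyl]oxolane-3,4-dicarboxylate
Product: 16 {(2,3-trans-3,4-cis-4,5-trans)-2,5-bis[3,4-bis(tert-butyldimethylsilyloxy)phenyl]oxolane-3,4-diyl}dimethanol (meso)
Conditions: i-Bu2AlH (6 equiv), CH2Cl2, −78 to 0 °C; Rochelle salt work-up
Reagents that add atoms: none
Why: Aluminium hydride reduction of both esters to primary alcohols, which touches no stereocentre and leaves aryl silyl ethers intact at low temperature.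

Step 11
Reactants: 16 {(2,3-trans-3,4-cis-4,5-trans)-2,5-bis[3,4-bis(tert-butyldimethylsilyloxy)phenyl]oxolane-3,4-diyl}dimethanol
Product: 17 {(2,3-trans-3,4-cis-4,5-trans)-2,5-bis[3,4-bis(tert-butyldimethylsilyloxy)phenyl]oxolane-3,4-diyl}dimethanediyl diacetate (meso)
Conditions: Ac2O (3 equiv), pyridine, DMAP (cat.), CH2Cl2, rt
Reagents that add atoms: acetic anhydride, CC(=O)OC(C)=O
Why: DMAP-catalysed acetylation of two unhindered primary alcohols under basic conditions that leave the benzylic ether centres alone.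

Step 12
Reactants: 17 {(2,3-trans-3,4-cis-4,5-trans)-2,5-bis[3,4-bis(tert-butyldimethylsilyloxy)phenyl]oxolane-3,4-diyl}dimethanediyl diacetate
Product: 18 [(2R,3S,4R,5S)-2,5-bis(3,4-dihydroxyphenyl)oxolane-3,4-diyl]dimethanediyl diacetate (meso; CNP0416169.1)
Conditions: TBAF (4.4 equiv), AcOH (5 equiv), THF, 0 °C, Ar
Reagents that add atoms: none
Why: Fluoride cleavage of aryl silyl ethers, buffered with acetic acid so that each phenoxide is protonated at once and neither acetate transfer nor catechol oxidation should occur.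

**Compound list**
1 | 3,4-dihydroxybenzaldehyde | O=Cc1ccc(O)c(O)c1 | starting material
2 | 3,4-bis(tert-butyldimethylsilyloxy)benzaldehyde | O=Cc1ccc(O[Si](C)(C)C(C)(C)C)c(O[Si](C)(C)C(C)(C)C)c1 | intermediate
3 | ethyl diazoacetate | CCOC(=O)C=[N+]=[N-] | starting material
4 | ethyl 3-[3,4-bis(tert-butyldimethylsilyloxy)phenyl]-3-oxopropanoate | CCOC(=O)CC(=O)c1ccc(O[Si](C)(C)C(C)(C)C)c(O[Si](C)(C)C(C)(C)C)c1 | intermediate
5 | ethyl glyoxylate | CCOC(=O)C=O | starting material
6 | diethyl 2-[3,4-bis(tert-butyldimethylsilyloxy)benzoyl]but-2-enedioate (E isomer drawn, geometry immaterial) | CCOC(=O)/C=C(/C(=O)OCC)C(=O)c1ccc(O[Si](C)(C)C(C)(C)C)c(O[Si](C)(C)C(C)(C)C)c1 | intermediate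
7 | [3,4-bis(tert-butyldimethylsilyloxy)phenyl]methanol | OCc1ccc(O[Si](C)(C)C(C)(C)C)c(O[Si](C)(C)C(C)(C)C)c1 | intermediate
8 | 4-(bromomethyl)-1,2-bis(tert-butyldimethylsilyloxy)benzene | BrCc1ccc(O[Si](C)(C)C(C)(C)C)c(O[Si](C)(C)C(C)(C)C)c1 | intermediate
9 | dimethyl sulfide | CSC | starting material
10 | [3,4-bis(tert-butyldimethylsilyloxy)benzyl]dimethylsulfonium bromide | C[S+](C)Cc1ccc(O[Si](C)(C)C(C)(C)C)c(O[Si](C)(C)C(C)(C)C)c1.[Br-] | intermediate
11 | [3,4-bis(tert-butyldimethylsilyloxy)phenyl](dimethylsulfonio)methanide (ylide, not isolated) | C[S+](C)[CH-]c1ccc(O[Si](C)(C)C(C)(C)C)c(O[Si](C)(C)C(C)(C)C)c1 | intermediate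
12 | zwitterionic Michael adduct of 11 and 6: sulfonium at the future C2, aroyl ester enolate across C4–C5 (equilibrating diastereomers, not isolated) | CCOC(=O)C(C([S+](C)C)c1ccc(O[Si](C)(C)C(C)(C)C)c(O[Si](C)(C)C(C)(C)C)c1)C(C(=O)OCC)=C([O-])c1ccc(O[Si](C)(C)C(C)(C)C)c(O[Si](C)(C)C(C)(C)C)c1 | intermediate
13 | diethyl trans-2,5-bis[3,4-bis(tert-butyldimethylsilyloxy)phenyl]-2,3-dihydrofuran-3,4-dicarboxylate (racemic, one enantiomer drawn) | CCOC(=O)[C@@H]1C(C(=O)OCC)=C(c2ccc(O[Si](C)(C)C(C)(C)C)c(O[Si](C)(C)C(C)(C)C)c2)O[C@H]1c1ccc(O[Si](C)(C)C(C)(C)C)c(O[Si](C)(C)C(C)(C)C)c1 | intermediate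
14 | diethyl (2,3-trans-3,4-cis-4,5-cis)-2,5-bis[3,4-bis(tert-butyldimethylsilyloxy)phenyl]oxolane-3,4-dicarboxylate (racemic, one enantiomer drawn) | CCOC(=O)[C@@H]1[C@H](C(=O)OCC)[C@H](c2ccc(O[Si](C)(C)C(C)(C)C)c(O[Si](C)(C)C(C)(C)C)c2)O[C@H]1c1ccc(O[Si](C)(C)C(C)(C)C)c(O[Si](C)(C)C(C)(C)C)c1 | intermediate
15 | diethyl (2,3-trans-3,4-cis-4,5-trans)-2,5-bis[3,4-bis(tert-butyldimethylsilyloxy)phenyl]oxolane-3,4-dicarboxylate (meso) | CCOC(=O)[C@@H]1[C@H](C(=O)OCC)[C@@H](c2ccc(O[Si](C)(C)C(C)(C)C)c(O[Si](C)(C)C(C)(C)C)c2)O[C@H]1c1ccc(O[Si](C)(C)C(C)(C)C)c(O[Si](C)(C)C(C)(C)C)c1 | intermediate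
16 | {(2,3-trans-3,4-cis-4,5-trans)-2,5-bis[3,4-bis(tert-butyldimethylsilyloxy)phenyl]oxolane-3,4-diyl}dimethanol (meso) | OC[C@@H]1[C@H](CO)[C@@H](c2ccc(O[Si](C)(C)C(C)(C)C)c(O[Si](C)(C)C(C)(C)C)c2)O[C@H]1c1ccc(O[Si](C)(C)C(C)(C)C)c(O[Si](C)(C)C(C)(C)C)c1 | intermediate
17 | {(2,3-trans-3,4-cis-4,5-trans)-2,5-bis[3,4-bis(tert-butyldimethylsilyloxy)phenyl]oxolane-3,4-diyl}dimethanediyl diacetate (meso) | CC(=O)OC[C@@H]1[C@H](COC(C)=O)[C@@H](c2ccc(O[Si](C)(C)C(C)(C)C)c(O[Si](C)(C)C(C)(C)C)c2)O[C@H]1c1ccc(O[Si](C)(C)C(C)(C)C)c(O[Si](C)(C)C(C)(C)C)c1 | intermediate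
18 | [(2R,3S,4R,5S)-2,5-bis(3,4-dihydroxyphenyl)oxolane-3,4-diyl]dimethanediyl diacetate (meso) | CC(=O)OC[C@@H]1[C@H](COC(C)=O)[C@@H](c2ccc(O)c(O)c2)O[C@H]1c1ccc(O)c(O)c1 | target

**Count**
Total steps: 12. Longest linear sequence: 10 steps (1 → 2 → 7 → 8 → 10 → 13 → 14 → 15 → 16 → 17 → 18; the acceptor branch 2 → 4 → 6 joins at step 7).

**Steps most likely to fail**

Step 8. What may go wrong: hydrogen may be delivered from the face of the C3 ester (wrong 3,4-relationship), uptake by the tetrasubstituted push–pull alkene may be slow, or the benzylic C–O bonds may be hydrogenolysed. The fallback sets out from 13 and returns at 16; it ties the two carboxyl carbons into a ring so that the ring fusion, not steric bias, fixes 3,4-cis.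
- LiBH4 in THF at 0 °C should reduce only the saturated C3 ester, because the C4 ester is a deactivated vinylogous carbonate, giving ethyl trans-2,5-bis[3,4-bis(tert-butyldimethylsilyloxy)phenyl]-3-(hydroxymethyl)-2,3-dihydrofuran-4-carboxylate F1.
- PPTS in toluene at 80 °C should lactonise it to the bicyclic enol-ether lactone 4,6-bis[3,4-bis(tert-butyldimethylsilyloxy)phenyl]-3a,4-dihydro-3H-furo[3,4-c]furan-1-one F2, whose ring-fusion alkene is strained and therefore more reactive.
- Hydrogenation over Rh/Al2O3 should then give the cis-fused lactone with the C5 aryl on the concave face, 4,6-bis[3,4-bis(tert-butyldimethylsilyloxy)phenyl]tetrahydro-1H,3H-furo[3,4-c]furan-1-one F3, since a trans-fused pair of five-membered rings is strongly disfavoured.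
- Catalytic BF3·OEt2 should move that aryl to the convex face with a larger bias than in the monocycle, giving the diexo lactone F4.
- LiBH4 in THF should reduce F4 to diol 16. Steps 8 to 10 are replaced.

Step 9. What may go wrong: the Lewis acid may strip aryl silyl groups; the ring-opened benzylic cation may lose the C4 proton or be trapped by an arene instead of reclosing; or ionisation may be too slow next to the C4 ester. The fallback sets out from 14 and returns at 18; it moves the epimerisation to the end, where free para-hydroxyl groups let the benzylic ether open through a para-quinone methide under much weaker acid and the neighbouring carbon carries CH2OAc, not an ester.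
- 14 is reduced with i-Bu2AlH to the 4,5-cis diol {(2,3-trans-3,4-cis-4,5-cis)-2,5-bis[3,4-bis(tert-butyldimethylsilyloxy)phenyl]oxolane-3,4-diyl}dimethanol F5.
- Acetylation with Ac2O/pyridine gives its diacetate F6.
- TBAF/AcOH gives the C5 epimer of the target, (2,3-trans-3,4-cis-4,5-cis)-2,5-bis(3,4-dihydroxyphenyl)oxolane-3,4-diyl]dimethanediyl diacetate F7.
- Catalytic CF3CO2H in CH2Cl2/MeCN at 0 °C to rt should equilibrate the benzylic centres to the meso arrangement 18.

Step 7. What may go wrong: the ylide may decay before it adds (Sommelet–Hauser rearrangement through the S-methylide, or self-condensation to a stilbene), or the base may desilylate the para-silyloxybenzyl sulfonium salt, which then collapses through a quinone methide. The fallback sets out from 2 and 4 and returns at 13; it is an oxidative radical [3+2] annulation.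
- Wittig olefination of 2 with Ph3P=CHCO2Et in CH2Cl2 gives ethyl (E)-3-[3,4-bis(tert-butyldimethylsilyloxy)phenyl]prop-2-enoate F8.
- Mn(OAc)3·2H2O (2.2 equiv) in AcOH at 60 °C should oxidise β-keto ester 4 to its α-radical, which adds to the ester-bearing alkene carbon of F8.
- The resulting benzylic radical is oxidised to the cation and captured by the ketone oxygen, which should give the same trans-dihydrofuran 13. Compounds 6 and 10 and steps 3 to 6 are then not needed.

**Further compounds**
F1 | step 8 | ethyl trans-2,5-bis[3,4-bis(tert-butyldimethylsilyloxy)phenyl]-3-(hydroxymethyl)-2,3-dihydrofuran-4-carboxylate (racemic) | OC[C@@H]1C(C(=O)OCC)=C(c2ccc(O[Si](C)(C)C(C)(C)C)c(O[Si](C)(C)C(C)(C)C)c2)O[C@H]1c1ccc(O[Si](C)(C)C(C)(C)C)c(O[Si](C)(C)C(C)(C)C)c1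
F2 | step 8 | 4,6-bis[3,4-bis(tert-butyldimethylsilyloxy)phenyl]-3a,4-dihydro-3H-furo[3,4-c]furan-1-one (racemic, 3a-H and 4-H trans) | O=C1OC[C@H]2[C@H](c3ccc(O[Si](C)(C)C(C)(C)C)c(O[Si](C)(C)C(C)(C)C)c3)OC(c3ccc(O[Si](C)(C)C(C)(C)C)c(O[Si](C)(C)C(C)(C)C)c3)=C12
F3 | step 8 | cis-fused 4,6-bis[3,4-bis(tert-butyldimethylsilyloxy)phenyl]tetrahydro-1H,3H-furo[3,4-c]furan-1-one, 4-aryl exo and 6-aryl endo (racemic) | O=C1OC[C@H]2[C@H](c3ccc(O[Si](C)(C)C(C)(C)C)c(O[Si](C)(C)C(C)(C)C)c3)O[C@@H](c3ccc(O[Si](C)(C)C(C)(C)C)c(O[Si](C)(C)C(C)(C)C)c3)[C@@H]12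
F4 | step 8 | cis-fused 4,6-bis[3,4-bis(tert-butyldimethylsilyloxy)phenyl]tetrahydro-1H,3H-furo[3,4-c]furan-1-one, both aryls exo (racemic) | O=C1OC[C@H]2[C@H](c3ccc(O[Si](C)(C)C(C)(C)C)c(O[Si](C)(C)C(C)(C)C)c3)O[C@H](c3ccc(O[Si](C)(C)C(C)(C)C)c(O[Si](C)(C)C(C)(C)C)c3)[C@@H]12
F5 | step 9 | {(2,3-trans-3,4-cis-4,5-cis)-2,5-bis[3,4-bis(tert-butyldimethylsilyloxy)phenyl]oxolane-3,4-diyl}dimethanol (racemic) | OC[C@@H]1[C@H](CO)[C@H](c2ccc(O[Si](C)(C)C(C)(C)C)c(O[Si](C)(C)C(C)(C)C)c2)O[C@H]1c1ccc(O[Si](C)(C)C(C)(C)C)c(O[Si](C)(C)C(C)(C)C)c1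
F6 | step 9 | {(2,3-trans-3,4-cis-4,5-cis)-2,5-bis[3,4-bis(tert-butyldimethylsilyloxy)phenyl]oxolane-3,4-diyl}dimethanediyl diacetate (racemic) | CC(=O)OC[C@@H]1[C@H](COC(C)=O)[C@H](c2ccc(O[Si](C)(C)C(C)(C)C)c(O[Si](C)(C)C(C)(C)C)c2)O[C@H]1c1ccc(O[Si](C)(C)C(C)(C)C)c(O[Si](C)(C)C(C)(C)C)c1
F7 | step 9 | [(2,3-trans-3,4-cis-4,5-cis)-2,5-bis(3,4-dihydroxyphenyl)oxolane-3,4-diyl]dimethanediyl diacetate (racemic C5 epimer of the target) | CC(=O)OC[C@@H]1[C@H](COC(C)=O)[C@H](c2ccc(O)c(O)c2)O[C@H]1c1ccc(O)c(O)c1
F8 | step 7 | ethyl (E)-3-[3,4-bis(tert-butyldimethylsilyloxy)phenyl]prop-2-enoate | CCOC(=O)/C=C/c1ccc(O[Si](C)(C)C(C)(C)C)c(O[Si](C)(C)C(C)(C)C)c1
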